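**Strategy.** All three units of the target are (2R,3R)-epicatechin, so one protected flavan is built and used three times. Everything rests on making its ring C from a 2,4,6-trifluorophenyl benzyloxymethyl ketone (ring A, C4, C3) and 3,4-bis(benzyloxy)benzoyl chloride (C2, O1, ring B). In one operation C-acylation joins C2 to C3 and the new enolate oxygen displaces an ortho fluoride to join O1 to C8a, giving a flavonol. The step exploits that C3 and C8a both flank C4: a temporary C4 carbonyl acidifies C3–H and activates C8a–F, and the two ortho C–F bonds of ring A are equivalent. Asymmetric hydrogenation then sets C2 and C3, and the C4 hydroxyl drives two 4β→6 couplings directed by C8 bromine.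

Key step: step 2

Remark 1: (R,R)-SINpEt·HBF4 is 1,3-bis[(R)-1-(naphthalen-1-yl)ethyl]-4,5-dihydroimidazolium tetrafluoroborate; it is assumed that this antipode leads to the 2R series in step 4, otherwise its mirror image is used.
Remark 2: the configuration at C4 of 12, 13 and 15 is of no consequence, because C4 is ionised or reduced later.

Step 1
Reactants: 1 1,3,5-trifluorobenzene; 2 2-(benzyloxy)-N-methoxy-N-methylacetamide
Product: 4 2-(benzyloxy)-1-(2,4,6-trifluorophenyl)ethan-1-one, via 2,4,6-trifluorophenyllithium 3 (not isolated)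
Conditions: n-BuLi (1.05 equiv), THF, −78 °C; then 2, −78 → −20 °C; aq NH4Cl
Reagents that add atoms: none
Why: Fluorine-directed ortho-lithiation takes a C–H flanked by two fluorines (all three are equivalent), and the aryllithium 3, kept at −78 °C to avoid loss of LiF to an aryne, should be acylated once by the N-methoxy-N-methylamide through its chelated tetrahedral adduct (Weinreb ketone synthesis).

Step 2
Reactants: 4 2-(benzyloxy)-1-(2,4,6-trifluorophenyl)ethan-1-one; 5 3,4-bis(benzyloxy)benzoyl chloride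
Product: 7 3-(benzyloxy)-2-[3,4-bis(benzyloxy)phenyl]-5,7-difluoro-4H-chromen-4-one, via lithium diketonate 6 (not isolated)
Conditions: LiN(SiMe3)2 (2.2 equiv), THF, −78 °C; 5, −78 → 0 °C; then DMF, 25 → 60 °C
Reagents that add atoms: none
Why: The lithium enolate of 4 is C-acylated at C3 by 5 (Claisen-type acylation, any enol ester being relayed to the C-acyl compound by the second equivalent of base), which makes C2–C3 and gives the diketonate 6. On warming in DMF the enolate oxygen that stems from the aroyl carbonyl of 5 adds to an ortho C–F carbon of ring A and fluoride leaves through an anionic σ-adduct (intramolecular SNAr), which makes O1–C8a. The closest known reaction type is the cycloacylation/SNAr route to chromones and 4-quinolones from 2-haloaryl carbonyl compounds. Ring C closes by a 6-exo-trig addition–elimination, since attack by the other enolate oxygen would need a four-membered ring. No stereocentre is formed: the step delivers the flat flavonol core, and C2 and C3 are set in step 4. The step needs ring closure to win over intermolecular displacement of the para fluoride, and this is secured because only the two equivalent ortho fluorines are within reach of the tethered oxygen and C8a is activated by the C4 carbonyl and the remaining fluorines.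

Step 3
Reactants: 7 3-(benzyloxy)-2-[3,4-bis(benzyloxy)phenyl]-5,7-difluoro-4H-chromen-4-one; 8 benzyl alcohol
Product: 10 3,5,7-tris(benzyloxy)-2-[3,4-bis(benzyloxy)phenyl]-4H-chromen-4-one, via 7-benzyloxy-5-fluoroflavone 9 (not isolated)
Conditions: 8 (2.5 equiv), NaH (2.5 equiv), THF/DMF, 0 → 70 °C
Reagents that add atoms: none
Why: Two nucleophilic aromatic substitutions by benzyl oxide should occur, because C7–F (para to C4a) and C5–F (ortho to C4a) are both activated by the C4 carbonyl; the unhindered C7 is expected to react first (9), and the fully substituted C2 is shielded against conjugate addition.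

Step 4
Reactants: 10 3,5,7-tris(benzyloxy)-2-[3,4-bis(benzyloxy)phenyl]-4H-chromen-4-one
Product: 12 (2R,3R,4R)-3,5,7-tris(benzyloxy)-2-[3,4-bis(benzyloxy)phenyl]-3,4-dihydro-2H-chromen-4-ol (all-cis), via cis-flavanone 11 (not isolated)
Conditions: H2 (100 bar), [Ru(cod)(2-methylallyl)2] (5 mol %), (R,R)-SINpEt·HBF4 (10 mol %), KOtBu (15 mol %), toluene, 40 °C
Reagents that add atoms: none
Why: Ruthenium–NHC-catalysed asymmetric hydrogenation of flavones should deliver H2 syn to one face of C2=C3 and so set C2 and C3 together as 2,3-cis (catalyst control), after which the same catalyst reduces the C4 carbonyl of 11 from the face opposite the axial 3-benzyloxy group (substrate control).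

Step 5
Reactants: 12 (2R,3R,4R)-3,5,7-tris(benzyloxy)-2-[3,4-bis(benzyloxy)phenyl]-3,4-dihydro-2H-chromen-4-ol
Product: 13 (2R,3R,4R)-3,5,7-tris(benzyloxy)-2-[3,4-bis(benzyloxy)phenyl]-8-bromo-3,4-dihydro-2H-chromen-4-ol
Conditions: NBS (1.0 equiv), NaHCO3, CH2Cl2, −78 → −30 °C
Reagents that add atoms: N-bromosuccinimide, O=C1CCC(=O)N1Br
Why: Electrophilic aromatic bromination of the trioxygenated ring A should take C8, which is less crowded than C6 between two benzyloxy groups, and the buffer keeps the acid-labile C4 alcohol from ionising.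

Step 6
Reactants: 13 (2R,3R,4R)-3,5,7-tris(benzyloxy)-2-[3,4-bis(benzyloxy)phenyl]-8-bromo-3,4-dihydro-2H-chromen-4-ol
Product: 14 (2R,3R)-3,5,7-tris(benzyloxy)-2-[3,4-bis(benzyloxy)phenyl]-8-bromo-3,4-dihydro-2H-chromene (8-bromo-penta-O-benzyl-epicatechin)
Conditions: Et3SiH (5 equiv), CF3CO2H (3 equiv), CH2Cl2 (dilute), −40 → −10 °C
Reagents that add atoms: none
Why: Ionic hydrogenation should remove the C4 hydroxyl, because acid ionises the benzylic alcohol to a cation stabilised by ring A and the excess silane traps it faster than another molecule can; C2 and C3 are not touched.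

Step 7
Reactants: 12 (2R,3R,4R)-3,5,7-tris(benzyloxy)-2-[3,4-bis(benzyloxy)phenyl]-3,4-dihydro-2H-chromen-4-ol
Product: 15 (2R,3R,4R)-3,5,7-tris(benzyloxy)-2-[3,4-bis(benzyloxy)phenyl]-6,8-dibromo-3,4-dihydro-2H-chromen-4-ol
Conditions: NBS (2.2 equiv), NaHCO3, CH2Cl2, −78 → 0 °C
Reagents that add atoms: N-bromosuccinimide, O=C1CCC(=O)N1Br
Why: Twofold electrophilic aromatic bromination should fill both free positions of ring A (C8, then C6), which is far more electron-rich than ring B, so that this electrophile cannot condense with itself.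

Step 8
Reactants: 13 (2R,3R,4R)-3,5,7-tris(benzyloxy)-2-[3,4-bis(benzyloxy)phenyl]-8-bromo-3,4-dihydro-2H-chromen-4-ol; 14 8-bromo-penta-O-benzyl-epicatechin
Product: 16 8-bromo-penta-O-benzyl-epicatechin-(4β→6)-8-bromo-penta-O-benzyl-epicatechin
Conditions: 14 (3 equiv), BF3·OEt2 (1.2 equiv), 4 Å MS, CH2Cl2, −78 → −30 °C, slow addition of 13; Et3N quench
Reagents that add atoms: none
Why: Lewis-acid ionisation of the C4 hydroxyl gives a benzylic cation that is attacked by C6 of 14, its only free ring-A position (Friedel–Crafts-type flavan coupling), anti to the pseudo-axial 3-benzyloxy group, so the new C4 centre should be 4β (3,4-trans); the excess of 14 suppresses self-condensation of 13.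

Step 9
Reactants: 15 (2R,3R,4R)-3,5,7-tris(benzyloxy)-2-[3,4-bis(benzyloxy)phenyl]-6,8-dibromo-3,4-dihydro-2H-chromen-4-ol; 16 the 4β→6 dimer
Product: 17 6,8-dibromo-penta-O-benzyl-epicatechin-(4β→6)-8-bromo-penta-O-benzyl-epicatechin-(4β→6)-8-bromo-penta-O-benzyl-epicatechin
Conditions: BF3·OEt2 (1.5 equiv), 4 Å MS, CH2Cl2, −78 → −20 °C; Et3N quench
Reagents that add atoms: none
Why: The same Friedel–Crafts-type coupling should join the C4 cation of 15, which has no free ring-A position of its own, to C6 of the upper unit of 16, the only unsubstituted ring-A carbon left, again anti to the 3-benzyloxy group (4β).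

Step 10
Reactants: 17 the protected, tetrabrominated trimer
Product: 18 epicatechin-(4β→6)-epicatechin-(4β→6)-epicatechin (CNP0163146.2)
Conditions: H2 (1 atm), Pd(OH)2/C, Et3N, THF/MeOH/H2O, rt
Reagents that add atoms: none
Why: Hydrogenolysis should cleave all fifteen benzyl ethers and the four aryl C–Br bonds, while Et3N takes up HBr so that the acid-labile interflavan bonds and the stereocentres stay intact.

**Compound list**
1 | 1,3,5-trifluorobenzene | Fc1cc(F)cc(F)c1 | starting material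
2 | 2-(benzyloxy)-N-methoxy-N-methylacetamide | CON(C)C(=O)COCc1ccccc1 | starting material
3 | 2,4,6-trifluorophenyllithium | [Li]c1c(F)cc(F)cc1F | intermediate (not isolated)
4 | 2-(benzyloxy)-1-(2,4,6-trifluorophenyl)ethan-1-one | O=C(COCc1ccccc1)c1c(F)cc(F)cc1F | intermediate
5 | 3,4-bis(benzyloxy)benzoyl chloride | ClC(=O)c1ccc(OCc2ccccc2)c(OCc2ccccc2)c1 | starting material
6 | 2-(benzyloxy)-1-[3,4-bis(benzyloxy)phenyl]-3-(2,4,6-trifluorophenyl)propane-1,3-dione, present as its lithium enolate | O=C(c1ccc(OCc2ccccc2)c(OCc2ccccc2)c1)C(OCc1ccccc1)C(=O)c1c(F)cc(F)cc1F | intermediate (not isolated)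
7 | 3-(benzyloxy)-2-[3,4-bis(benzyloxy)phenyl]-5,7-difluoro-4H-chromen-4-one | O=c1c(OCc2ccccc2)c(-c2ccc(OCc3ccccc3)c(OCc3ccccc3)c2)oc2cc(F)cc(F)c12 | intermediate
8 | benzyl alcohol | OCc1ccccc1 | starting material
9 | 3,7-bis(benzyloxy)-2-[3,4-bis(benzyloxy)phenyl]-5-fluoro-4H-chromen-4-one | O=c1c(OCc2ccccc2)c(-c2ccc(OCc3ccccc3)c(OCc3ccccc3)c2)oc2cc(OCc3ccccc3)cc(F)c12 | intermediate (not isolated)
10 | 3,5,7-tris(benzyloxy)-2-[3,4-bis(benzyloxy)phenyl]-4H-chromen-4-one | O=c1c(OCc2ccccc2)c(-c2ccc(OCc3ccccc3)c(OCc3ccccc3)c2)oc2cc(OCc3ccccc3)cc(OCc3ccccc3)c12 | intermediate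
11 | (2R,3S)-3,5,7-tris(benzyloxy)-2-[3,4-bis(benzyloxy)phenyl]-2,3-dihydro-4H-chromen-4-one (2,3-cis) | C(c5ccccc5)Oc1cc(OCc5ccccc5)c2c(c1)O[C@H](c6ccc(OCc5ccccc5)c(OCc5ccccc5)c6)[C@H](OCc5ccccc5)C2=O | intermediate (not isolated)
12 | (2R,3R,4R)-3,5,7-tris(benzyloxy)-2-[3,4-bis(benzyloxy)phenyl]-3,4-dihydro-2H-chromen-4-ol (all-cis) | C(c5ccccc5)Oc1cc(OCc5ccccc5)c2c(c1)O[C@H](c6ccc(OCc5ccccc5)c(OCc5ccccc5)c6)[C@H](OCc5ccccc5)[C@@H]2O | intermediate
13 | (2R,3R,4R)-3,5,7-tris(benzyloxy)-2-[3,4-bis(benzyloxy)phenyl]-8-bromo-3,4-dihydro-2H-chromen-4-ol | C(c5ccccc5)Oc1cc(OCc5ccccc5)c2c(c1Br)O[C@H](c6ccc(OCc5ccccc5)c(OCc5ccccc5)c6)[C@H](OCc5ccccc5)[C@@H]2O | intermediate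
14 | (2R,3R)-3,5,7-tris(benzyloxy)-2-[3,4-bis(benzyloxy)phenyl]-8-bromo-3,4-dihydro-2H-chromene | C(c5ccccc5)Oc1cc(OCc5ccccc5)c2c(c1Br)O[C@H](c6ccc(OCc5ccccc5)c(OCc5ccccc5)c6)[C@H](OCc5ccccc5)C2 | intermediate
15 | (2R,3R,4R)-3,5,7-tris(benzyloxy)-2-[3,4-bis(benzyloxy)phenyl]-6,8-dibromo-3,4-dihydro-2H-chromen-4-ol | C(c5ccccc5)Oc1c(Br)c(OCc5ccccc5)c2c(c1Br)O[C@H](c6ccc(OCc5ccccc5)c(OCc5ccccc5)c6)[C@H](OCc5ccccc5)[C@@H]2O | intermediate
16 | 8-bromo-penta-O-benzyl-epicatechin-(4β→6)-8-bromo-penta-O-benzyl-epicatechin (both units 2R,3R; upper unit 3,4-trans) | c1c(OCc5ccccc5)c(Br)c2c(c1OCc5ccccc5)[C@H](c1c(OCc5ccccc5)c(Br)c3c(c1OCc5ccccc5)C[C@@H](OCc5ccccc5)[C@@H](c6ccc(OCc5ccccc5)c(OCc5ccccc5)c6)O3)[C@@H](OCc5ccccc5)[C@@H](c6ccc(OCc5ccccc5)c(OCc5ccccc5)c6)O2 | intermediate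
17 | 6,8-dibromo-penta-O-benzyl-epicatechin-(4β→6)-8-bromo-penta-O-benzyl-epicatechin-(4β→6)-8-bromo-penta-O-benzyl-epicatechin (all units 2R,3R; both linked C4 centres 3,4-trans) | C(c5ccccc5)Oc1c(Br)c(OCc5ccccc5)c2c(c1Br)O[C@H](c6ccc(OCc5ccccc5)c(OCc5ccccc5)c6)[C@H](OCc5ccccc5)[C@H]2c1c(OCc5ccccc5)c(Br)c2c(c1OCc5ccccc5)[C@H](c1c(OCc5ccccc5)c(Br)c3c(c1OCc5ccccc5)C[C@@H](OCc5ccccc5)[C@@H](c6ccc(OCc5ccccc5)c(OCc5ccccc5)c6)O3)[C@@H](OCc5ccccc5)[C@@H](c6ccc(OCc5ccccc5)c(OCc5ccccc5)c6)O2 | intermediate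
18 | epicatechin-(4β→6)-epicatechin-(4β→6)-epicatechin (all units 2R,3R; both linked C4 centres 4S, 3,4-trans) | Oc1cc(O)c2c(c1)O[C@H](c1ccc(O)c(O)c1)[C@H](O)[C@H]2c1c(O)cc2c(c1O)[C@H](c1c(O)cc3c(c1O)C[C@@H](O)[C@@H](c1ccc(O)c(O)c1)O3)[C@@H](O)[C@@H](c1ccc(O)c(O)c1)O2 | target

**Totals.** Total step count: 10. Longest linear sequence: 9 steps (1, 2, 3, 4, 5, 6, 8, 9, 10).

**Steps most likely to fail**

Step 4. The catalyst may discriminate poorly between the faces of the tetrasubstituted, alkoxy-bearing C2=C3 bond, and the base may epimerise C3 while the intermediate flavanone waits for carbonyl reduction. The fallback sets out from 10 and comes back at 14, 16 and 17. It removes the C4 oxygen first: LiAlH4 (THF, reflux) should reduce 10 to 3,5,7-tris(benzyloxy)-2-[3,4-bis(benzyloxy)phenyl]-4H-chromene F2. Its isolated enol ether double bond is then hydrogenated with a chiral iridium N,P-ligand catalyst ([Ir(cod)(L)][B(C6H3(CF3)2)4], L a phosphinooxazoline, H2, CH2Cl2) to penta-O-benzyl-epicatechin F3, with syn addition again giving 2,3-cis. DDQ in wet CH2Cl2 puts oxygen back at C4 and gives the 4β-alcohol F4, the C4 epimer of 12, which ionises to the same cation. NBS as in steps 5 and 7 gives the 8-bromo alcohol F5 and the 6,8-dibromo alcohol F6. F5 is reduced as in step 6 to 14, F5 and 14 give 16 as in step 8, and F6 and 16 give 17 as in step 9.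

Step 2. O-acylation may compete, and the doubly stabilised diketonate may close too slowly, so that intermolecular displacement of the para fluoride takes over. The fallback sets out from 4 and comes back at 7, and still forms C2–C3 and O1–C8a in one operation. Ketone 4 and commercial 3,4-bis(benzyloxy)benzaldehyde are treated with Cs2CO3 in DMF: aldol addition is followed by SNAr of the more nucleophilic secondary alkoxide at the ortho fluoride, giving the racemic trans-3-(benzyloxy)-2-[3,4-bis(benzyloxy)phenyl]-5,7-difluoro-2,3-dihydro-4H-chromen-4-one F1. DDQ (dioxane, 90 °C) then dehydrogenates C2–C3 to give 7.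

Step 9. The bromine-deactivated C4 cation may be captured too slowly by the crowded C6 of the dimer, and the acid may cleave and scramble the interflavan bond already present. The fallback sets out from 15 and 14 and comes back at 17; it builds the trimer from the top so that the monomer 14, used in excess, is the nucleophile in both couplings. Coupling of 15 with 14 (BF3·OEt2, −78 °C) gives the top–middle dimer F7. DDQ with 2-ethoxyethanol (CH2Cl2, rt) oxidises its only benzylic CH2, C4 of the lower unit, to the 4β-(2-ethoxyethoxy) ether F8. TMSOTf-mediated coupling of F8 with 14 then gives 17.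

**Further compounds**
F1 | step 2 | rac-(2R,3R)-3-(benzyloxy)-2-[3,4-bis(benzyloxy)phenyl]-5,7-difluoro-2,3-dihydro-4H-chromen-4-one (2,3-trans, one enantiomer drawn) | Fc1cc(F)c2c(c1)O[C@H](c6ccc(OCc5ccccc5)c(OCc5ccccc5)c6)[C@@H](OCc5ccccc5)C2=O
F2 | step 4 | 3,5,7-tris(benzyloxy)-2-[3,4-bis(benzyloxy)phenyl]-4H-chromene | C(c5ccccc5)Oc1cc(OCc5ccccc5)c2c(c1)OC(c6ccc(OCc5ccccc5)c(OCc5ccccc5)c6)=C(OCc5ccccc5)C2
F3 | step 4 | (2R,3R)-3,5,7-tris(benzyloxy)-2-[3,4-bis(benzyloxy)phenyl]-3,4-dihydro-2H-chromene | C(c5ccccc5)Oc1cc(OCc5ccccc5)c2c(c1)O[C@H](c6ccc(OCc5ccccc5)c(OCc5ccccc5)c6)[C@H](OCc5ccccc5)C2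
F4 | step 4 | (2R,3R,4S)-3,5,7-tris(benzyloxy)-2-[3,4-bis(benzyloxy)phenyl]-3,4-dihydro-2H-chromen-4-ol (3,4-trans) | C(c5ccccc5)Oc1cc(OCc5ccccc5)c2c(c1)O[C@H](c6ccc(OCc5ccccc5)c(OCc5ccccc5)c6)[C@H](OCc5ccccc5)[C@H]2O
F5 | step 4 | (2R,3R,4S)-3,5,7-tris(benzyloxy)-2-[3,4-bis(benzyloxy)phenyl]-8-bromo-3,4-dihydro-2H-chromen-4-ol | C(c5ccccc5)Oc1cc(OCc5ccccc5)c2c(c1Br)O[C@H](c6ccc(OCc5ccccc5)c(OCc5ccccc5)c6)[C@H](OCc5ccccc5)[C@H]2O
F6 | step 4 | (2R,3R,4S)-3,5,7-tris(benzyloxy)-2-[3,4-bis(benzyloxy)phenyl]-6,8-dibromo-3,4-dihydro-2H-chromen-4-ol | C(c5ccccc5)Oc1c(Br)c(OCc5ccccc5)c2c(c1Br)O[C@H](c6ccc(OCc5ccccc5)c(OCc5ccccc5)c6)[C@H](OCc5ccccc5)[C@H]2O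
F7 | step 9 | 6,8-dibromo-penta-O-benzyl-epicatechin-(4β→6)-8-bromo-penta-O-benzyl-epicatechin | C(c5ccccc5)Oc1c(Br)c(OCc5ccccc5)c2c(c1Br)O[C@H](c6ccc(OCc5ccccc5)c(OCc5ccccc5)c6)[C@H](OCc5ccccc5)[C@H]2c1c(OCc5ccccc5)c(Br)c2c(c1OCc5ccccc5)C[C@@H](OCc5ccccc5)[C@@H](c6ccc(OCc5ccccc5)c(OCc5ccccc5)c6)O2
F8 | step 9 | 6,8-dibromo-penta-O-benzyl-epicatechin-(4β→6)-8-bromo-4β-(2-ethoxyethoxy)-penta-O-benzyl-epicatechin | C(c5ccccc5)Oc1c(Br)c(OCc5ccccc5)c2c(c1Br)O[C@H](c6ccc(OCc5ccccc5)c(OCc5ccccc5)c6)[C@H](OCc5ccccc5)[C@H]2c1c(OCc5ccccc5)c(Br)c2c(c1OCc5ccccc5)[C@H](OCCOCC)[C@@H](OCc5ccccc5)[C@@H](c6ccc(OCc5ccccc5)c(OCc5ccccc5)c6)O2
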